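**Counting half-lives.** Time was my unit: I asked how many half-lives of the electrophile the amber flask would pass through by 2.5 h, the end of dosing.

in all of them: electrophile 0.10 M
- amber: nucleophile 0.13 M; buffer base 0.30 M (fed, over 2.5 h); buffer acid 0.010 M; the very flask that is asked about, followed so far; the fed solution adds 0.10 times the starting volume
- green: nucleophile 0.20 M; buffer base 0.30 M (fed, over 2.5 h); buffer acid 0.010 M; run made earlier; the fed solution adds 0.10 times the starting volume
- flask: nucleophile 0.130 M; buffer base 0.300 M (fed, over 2.5 h); buffer acid 0.0100 M; the fed solution adds 0.10 times the starting volume; time 2.5 h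

| run | time / min | electrophile / % | target / % |
|---|---|---|---|
| amber | 5.00 | 92.5 | 3.2 |
| amber | 15.0 | 84.9 | 12.7 |
| amber | 30.0 | 69.4 | 23.9 |
| amber | 40.0 | 64.5 | 28.0 |
| amber | 60.0 | 53.6 | 37.5 |
| green | 20.0 | 70.6 | 27.1 |
| green | 40.0 | 49.8 | 41.7 |
| green | 60.0 | 37.3 | 50.3 |
| green | 80.0 | 27.5 | 54.3 |
| green | 120 | 16.5 | 61.9 |

(scatter of a reading: 1 percentage point)

* part of the electrophile that has reacted at 2.5 h
* pH of the solution at 2.5 h

- acid is the free proton; pH is minus the decimal logarithm of its molar concentration
- a species is counted by the electrophile in it: one side product counts as two
- amounts and yields of leaving group count crystals too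
- charges are per starting volume, the dose included; the dosed solution carries all of it
- given per volume of solution although it is solid: crystals
- steps under discussion: electrophile + nucleophile -> acid + target + leaving group; buffer acid <-> buffer base + acid; crystals <-> leaving group; electrophile + target -> side product; protonated nucleophile <-> nucleophile + acid
- the earlier runs do not show the pH; that part of a forecast is a guess

**Starting rate.** The first green reading gave a fractional loss of electrophile, averaged over that interval, of 1.04 h⁻¹. I took this as proportional to [nucleophile], which gave the amber flask 0.679 h⁻¹. The starting half-life, the time in which the electrophile would halve at that opening rate, was therefore 1.02 h, and unslowed the amber flask would pass 2.45 half-lives.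

**The slowing.** By 60.0 min, the amber balance of target and side product put the nucleophile not yet used, free or protonated, at 0.677 of its charge. In the amber flask the feed would dilute the rate by a factor of 0.909 by the end. The amber readings from 30.0 min to 60.0 min showed a rate of 0.517 h⁻¹, less than my opening figure, with the side step's added loss included. The first amber hour had used 0.900 half-lives. Holding that later rate, diluted, for the remaining time added 1.02. My count for the amber flask was 1.92, a slowing factor of 0.783, so I reckoned 73.5% reacted. The runs show no pH, so I reckoned none.

**The forecast.** It gave 76% reacted, more than my count, and a guessed pH of 7, holding that “the dosed base keeps up with the acid formed”.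

**The result.** The amber flask gave 76.6% reacted and pH 9.82, above the forecast's guess.

    electrophile + nucleophile → acid + target + leaving group (k = 5.56 M⁻¹ h⁻¹)
    buffer acid ⇌ buffer base + acid, settled at all times (K = 5.00 × 10⁻¹⁰ M)
    crystals ⇌ leaving group, rate k3*(cs3 - [leaving group]) while solid is left; crystals form when [leaving group] > cs3 (solubility = 0.0890 M, k = 4.20 h⁻¹)
    electrophile + target → side product (k = 3.76 M⁻¹ h⁻¹)
    protonated nucleophile ⇌ nucleophile + acid, settled at all times (K = 1.30 × 10⁻⁸ M)

The 23% of electrophile left in the amber flask amounts to 2.10 half-lives. A neighbour flask held 0.033 M of nucleophile, 0.330 equiv, less than the electrophile, so nucleophile was the limiting reagent there. Scaling by [nucleophile] gave the neighbour a starting half-life of 4.02 h, hence 0.622 half-lives in 2.5 h. The amber slowing factor, carried over unchanged, cut this to 0.486, for a reckoned 71.4% of electrophile left. The neighbour held 71% of its electrophile at 2.50 h.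

The data were computed with constants of no real substance; scatter was added.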